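## Retrosynthetic overview

1. Target ⇐ 5-ketone (1,2-reduction) ⇐ 1(10)E,2Z-diene (double dioxirane epoxidation) ⇐ lactone ring closed by carbonylation of a C7-ethynyl/C6-OH pair.
2. Ten-membered ring ⇐ photochemical 6π ring opening (C5–C10 cleavage) of a trans-fused 5-silyloxy bicyclic 1,3-diene; the enol silyl ether released becomes the 4(15)-en-5-one.
3. C6/C7/C8 triad ⇐ set on the rigid bicycle by hydroxyl-directed epoxidation and trans-diaxial acetylide opening.
4. Ring B ⇐ ring-closing metathesis of a C10-allyl and a C5-(1-acetoxyallyl) group.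
5. Ring A (C1–C5, C10, C14, C15) ⇐ 2,6-dimethylphenol, dearomatised and desymmetrised by catalytic asymmetric ortho-C-allylation. Ring order: A, B, ten-membered ring, lactone, epoxides.

Assumption: atom labels C1–C15 are those of the germacrane skeleton of the target (lactone C12 on O–C6, angelate on O–C8, C9 = CH2, C14 on C10, C15 on C4) and are kept for all intermediates; the ligand antipode in step 1 is taken as the one that delivers (R)-3.

## Route

Step 1
Reactants: 1 2,6-dimethylphenol; 2 allyl methyl carbonate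
Product: 3 (R)-6-allyl-2,6-dimethylcyclohexa-2,4-dien-1-one
Conditions: Pd2(dba)3 (2.5 mol %), (S)-t-BuPHOX (6 mol %), toluene, 0 → 23 °C; used at once, kept cold
Reagents that add atoms: none
Why: Proposed new method: a palladium-catalysed asymmetric dearomative allylic alkylation (Tsuji–Trost type) in which zerovalent palladium ionises 2, the released methoxide deprotonates 1, and the O-bound aryloxide–allyl complex of divalent palladium collapses by inner-sphere seven-membered reductive elimination that can reach only an ortho carbon (O-allylation is reversible, para attack is out of reach), the chiral P,N-ligand choosing between the two enantiotopic faces of either ortho carbon of the mirror-symmetric phenoxide and so setting the quaternary C10 as R; the closest known reaction types are the palladium–phosphinooxazoline decarboxylative asymmetric allylic alkylation of ketone enolates, the palladium-catalysed asymmetric allylic dearomatisation of 2-naphthols, and the racemic ortho-C-allylation of sodium 2,6-dimethylphenoxide in non-polar solvents.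

Step 2
Reactants: 4 acrolein; 5 acetyl bromide
Product: 6 3-bromoprop-1-en-1-yl acetate (E/Z mixture)
Conditions: ZnCl2 (1 mol %), CH2Cl2, −20 → 0 °C
Reagents that add atoms: none
Why: 1,4-addition of the acyl bromide across the enal (bromide to the terminal carbon, acetyl to the enol oxygen) gives the γ-acetoxyallyl bromide; no stereocentre is formed and the E/Z mixture is used as such because the derived allylzinc equilibrates.

Step 3
Reactants: 3 (R)-6-allyl-2,6-dimethylcyclohexa-2,4-dien-1-one; 6 3-bromoprop-1-en-1-yl acetate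
Product: 8 (1S)-1-[(1S,6R)-6-allyl-2,6-dimethyl-1-(triethylsilyloxy)cyclohexa-2,4-dien-1-yl]prop-2-en-1-yl acetate, via bromozinc alkoxide 7 (not isolated)
Conditions: Zn dust (activated), THF, 0 °C; then TESOTf, 2,6-lutidine, −40 → 0 °C
Reagents that add atoms: triethylsilyl trifluoromethanesulfonate (TESOTf), CC[Si](CC)(CC)OS(=O)(=O)C(F)(F)F
Why: Barbier-type γ-acyloxyallylation in which the internally chelated (Z)-γ-acetoxyallylzinc adds 1,2 to C5 through a chair (Zimmerman–Traxler) transition state on the ring face carrying the C10 methyl (away from the larger allyl group, C10 pseudo-equatorial), which sets C5 with its oxygen anti to the methyl and C6 threo to it, the zinc alkoxide then being silylated in the same flask; the facial preference is expected to be moderate and the minor C5 epimer is removed by chromatography.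

Step 4
Reactants: 8 (1S)-1-[(1S,6R)-6-allyl-2,6-dimethyl-1-(triethylsilyloxy)cyclohexa-2,4-dien-1-yl]prop-2-en-1-yl acetate
Product: 9 (4aS,5S,8aR)-4,8a-dimethyl-4a-(triethylsilyloxy)-4a,5,8,8a-tetrahydronaphthalen-5-yl acetate (trans ring fusion; acetoxy on the face of the 8a-methyl)
Conditions: second-generation Grubbs catalyst (5 mol %), CH2Cl2, 40 °C
Reagents that add atoms: none
Why: ring-closing metathesis of the two terminal alkenes closes the six-membered ring B (C7=C8) without touching a stereocentre, and the anti disposition of C6 and C9 makes the fusion trans.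

Step 5
Reactants: 9 (4aS,5S,8aR)-4,8a-dimethyl-4a-(triethylsilyloxy)-4a,5,8,8a-tetrahydronaphthalen-5-yl acetate
Product: 10 (4aS,5S,8aR)-4,8a-dimethyl-4a-(triethylsilyloxy)-4a,5,8,8a-tetrahydronaphthalen-5-ol
Conditions: K2CO3 (0.2 equiv), MeOH, 0 °C
Reagents that add atoms: none
Why: base-catalysed transesterification (Zemplén-type methanolysis) frees the secondary allylic alcohol while the tertiary silyl ether stays in place, silyl migration being impossible because O5 and O6 are trans-diaxial on the locked bicycle.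

Step 6
Reactants: 10 (4aS,5S,8aR)-4,8a-dimethyl-4a-(triethylsilyloxy)-4a,5,8,8a-tetrahydronaphthalen-5-ol
Product: 11 (4aS,5S,6R,7S,8aR)-6,7-epoxy-4,8a-dimethyl-4a-(triethylsilyloxy)-4a,5,6,7,8,8a-hexahydronaphthalen-5-ol (epoxide cis to the 5-OH and to the 8a-methyl)
Conditions: VO(acac)2 (5 mol %), t-BuOOH (1.2 equiv), toluene, 0 °C
Reagents that add atoms: tert-butyl hydroperoxide, CC(C)(C)OO
Why: hydroxyl-directed vanadium-catalysed epoxidation (Sharpless–Michaelson type) delivers oxygen to C7=C8 syn to the pseudoaxial C6–OH, setting C7 and C8, while the ring A diene has no free hydroxyl to direct the metal and reacts far more slowly.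

Step 7
Reactants: 11 (4aS,5S,6R,7S,8aR)-6,7-epoxy-4,8a-dimethyl-4a-(triethylsilyloxy)-4a,5,6,7,8,8a-hexahydronaphthalen-5-ol; 12 lithium acetylide–ethylenediamine complex (LiC≡CH·H2NCH2CH2NH2)
Product: 13 (4aS,5S,6R,7S,8aR)-6-ethynyl-4,8a-dimethyl-4a-(triethylsilyloxy)-4a,5,6,7,8,8a-hexahydronaphthalene-5,7-diol (both hydroxyls on the face of the 8a-methyl, ethynyl on the opposite face)
Conditions: 12 (4 equiv), DMSO, 23 → 45 °C; H2O work-up
Reagents that add atoms: none
Why: trans-diaxial (Fürst–Plattner) SN2 opening of the epoxide on the locked trans-fused chair, the acetylide entering axially at C7 from the face opposite the epoxide (inversion at C7, C8–O retained), so that O6 and O8 are cis and the new C7–C bond is trans to both; the cis epoxy alkoxide cannot undergo Payne rearrangement.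

Step 8
Reactants: 13 (4aS,5S,6R,7S,8aR)-6-ethynyl-4,8a-dimethyl-4a-(triethylsilyloxy)-4a,5,6,7,8,8a-hexahydronaphthalene-5,7-diol; 14 angelic acid ((Z)-2-methylbut-2-enoic acid)
Product: 15 (4aS,5S,6S,7S,8aR)-6-ethynyl-5-hydroxy-4,8a-dimethyl-4a-(triethylsilyloxy)-4a,5,6,7,8,8a-hexahydronaphthalen-7-yl (Z)-2-methylbut-2-enoate
Conditions: 14 (1.5 equiv), 2,4,6-trichlorobenzoyl chloride, Et3N, toluene, 23 °C; then 13, 80 °C (no DMAP)
Reagents that add atoms: none
Why: Yamaguchi-type esterification through the mixed anhydride, run without a nucleophilic catalyst so that the (Z)-enoate does not isomerise to the tiglate, acylates the C8 hydroxyl (next to a CH2) in preference to the C6 hydroxyl, which is neopentyl-like beside the fully substituted silyloxy carbon; no stereocentre changes.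

Step 9
Reactants: 15 (4aS,5S,6S,7S,8aR)-6-ethynyl-5-hydroxy-4,8a-dimethyl-4a-(triethylsilyloxy)-4a,5,6,7,8,8a-hexahydronaphthalen-7-yl (Z)-2-methylbut-2-enoate
Product: 17 (6S,7S,8S,1(10)E,2Z)-7-ethynyl-6-hydroxy-10-methyl-4-methylene-5-oxocyclodeca-1(10),2-dien-8-yl (Z)-2-methylbut-2-enoate, via triethylsilyl trienol ether 16 (not isolated)
Conditions: hν (300 nm, borosilicate filter), degassed MeCN, −30 °C; then Pd(OAc)2 (1.2 equiv), −30 → 23 °C
Reagents that add atoms: none
Why: photochemical conrotatory 6π electrocyclic ring opening of the trans-fused cyclohexa-1,3-diene cleaves C5–C10 and, because the two pseudo-equatorial ring B bonds must both turn outward, gives the ten-membered ring with 1(10)E and 2Z geometry (the course known for trans-fused eudesma-1,3-dienes and steroidal 5,7-dienes), after which Saegusa–Ito oxidation of the regiodefined enol silyl ether gives the 4(15)-en-5-one, the only β-hydrogens available being those of C15; C6, C7 and C8 are untouched.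

Step 10
Reactants: 17 (6S,7S,8S,1(10)E,2Z)-7-ethynyl-6-hydroxy-10-methyl-4-methylene-5-oxocyclodeca-1(10),2-dien-8-yl (Z)-2-methylbut-2-enoate
Product: 18 (6S,7R,8S)-8-angeloyloxy-5-oxogermacra-1(10)E,2Z,4(15),11(13)-tetraen-12,6-olide
Conditions: PdCl2 (5 mol %), thiourea (10 mol %), CO (1 atm), acetone, 50 °C
Reagents that add atoms: carbon monoxide, [C-]#[O+]
Why: palladium-catalysed cyclocarbonylation of the homopropargylic alcohol, in which the alkoxycarbonyl–palladium species formed on O6 adds syn across the ethynyl group and protonolysis releases the trans-fused α-methylene-γ-butyrolactone; O8 is blocked as the angelate and no stereocentre is altered.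

Step 11
Reactants: 18 (6S,7R,8S)-8-angeloyloxy-5-oxogermacra-1(10)E,2Z,4(15),11(13)-tetraen-12,6-olide
Product: 19 (1R,2S,3S,6S,7R,8S,10R)-8-angeloyloxy-1,10:2,3-diepoxy-5-oxogermacra-4(15),11(13)-dien-12,6-olide
Conditions: dimethyldioxirane (2.5 equiv), acetone, −20 → 0 °C
Reagents that add atoms: dimethyldioxirane, CC1(C)OO1
Why: electrophilic dioxirane epoxidation touches only the electron-rich 1(10),2-diene (enone, α-methylene lactone and angelate are deactivated), the E-trisubstituted alkene being attacked from the outer face of the folded ring and the Z-alkene then anti to the new C1–O bond, which sets C1, C10, C2 and C3.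

Step 12
Reactants: 19 (1R,2S,3S,6S,7R,8S,10R)-8-angeloyloxy-1,10:2,3-diepoxy-5-oxogermacra-4(15),11(13)-dien-12,6-olide
Product: 20 (1R,2S,3S,5R,6S,7R,8S,10R)-8-angeloyloxy-1,10:2,3-diepoxy-5-hydroxygermacra-4(15),11(13)-dien-12,6-olide (CNP0038366.2)
Conditions: NaBH4 (1 equiv), CeCl3·7H2O (1.2 equiv), MeOH, −78 °C
Reagents that add atoms: none
Why: Luche 1,2-reduction, hydride adding to the exo-methylene ketone anti to the C6–O bond (Felkin–Anh polar model, outer face of the ring) to give the (5R)-alcohol cis to the lactone oxygen, while the cold cerium conditions spare the α-methylene lactone, the epoxides and the angelate.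

## Compound list

1 | 2,6-dimethylphenol | Cc1cccc(C)c1O | starting material
2 | allyl methyl carbonate | C=CCOC(=O)OC | starting material
3 | (R)-6-allyl-2,6-dimethylcyclohexa-2,4-dien-1-one | C=CC[C@]1(C)C=CC=C(C)C1=O | intermediate
4 | acrolein | C=CC=O | starting material
5 | acetyl bromide | CC(=O)Br | starting material
6 | 3-bromoprop-1-en-1-yl acetate (E/Z mixture) | CC(=O)OC=CCBr | intermediate
7 | bromozinc (1S,6R)-1-[(1S)-1-acetoxyprop-2-en-1-yl]-6-allyl-2,6-dimethylcyclohexa-2,4-dien-1-olate | C=CC[C@]1(C)C=CC=C(C)[C@@]1(O[Zn]Br)[C@@H](OC(C)=O)C=C | intermediate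
8 | (1S)-1-[(1S,6R)-6-allyl-2,6-dimethyl-1-(triethylsilyloxy)cyclohexa-2,4-dien-1-yl]prop-2-en-1-yl acetate | C=CC[C@]1(C)C=CC=C(C)[C@@]1(O[Si](CC)(CC)CC)[C@@H](OC(C)=O)C=C | intermediate
9 | (4aS,5S,8aR)-4,8a-dimethyl-4a-(triethylsilyloxy)-4a,5,8,8a-tetrahydronaphthalen-5-yl acetate | CC(=O)O[C@H]2C=CC[C@]3(C)C=CC=C(C)[C@@]23O[Si](CC)(CC)CC | intermediate
10 | (4aS,5S,8aR)-4,8a-dimethyl-4a-(triethylsilyloxy)-4a,5,8,8a-tetrahydronaphthalen-5-ol | O[C@H]2C=CC[C@]3(C)C=CC=C(C)[C@@]23O[Si](CC)(CC)CC | intermediate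
11 | (4aS,5S,6R,7S,8aR)-6,7-epoxy-4,8a-dimethyl-4a-(triethylsilyloxy)-4a,5,6,7,8,8a-hexahydronaphthalen-5-ol | O[C@H]2[C@H]4O[C@H]4C[C@]3(C)C=CC=C(C)[C@@]23O[Si](CC)(CC)CC | intermediate
12 | lithium acetylide–ethylenediamine complex | [Li+].[C-]#C.NCCN | starting material
13 | (4aS,5S,6R,7S,8aR)-6-ethynyl-4,8a-dimethyl-4a-(triethylsilyloxy)-4a,5,6,7,8,8a-hexahydronaphthalene-5,7-diol | O[C@H]2[C@H](C#C)[C@@H](O)C[C@]3(C)C=CC=C(C)[C@@]23O[Si](CC)(CC)CC | intermediate
14 | angelic acid ((Z)-2-methylbut-2-enoic acid) | C/C=C(/C)C(=O)O | starting material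
15 | (4aS,5S,6S,7S,8aR)-6-ethynyl-5-hydroxy-4,8a-dimethyl-4a-(triethylsilyloxy)-4a,5,6,7,8,8a-hexahydronaphthalen-7-yl (Z)-2-methylbut-2-enoate | O[C@H]2[C@H](C#C)[C@@H](OC(=O)/C(C)=C\C)C[C@]3(C)C=CC=C(C)[C@@]23O[Si](CC)(CC)CC | intermediate
16 | (6S,7S,8S,1(10)E,2Z,4Z)-7-ethynyl-6-hydroxy-4,10-dimethyl-5-(triethylsilyloxy)cyclodeca-1(10),2,4-trien-8-yl (Z)-2-methylbut-2-enoate (C6 trans to C3 across C4=C5) | O[C@H]2[C@H](C#C)[C@@H](OC(=O)/C(C)=C\C)C/C(C)=C/C=C\C(C)=C2/O[Si](CC)(CC)CC | intermediate
17 | (6S,7S,8S,1(10)E,2Z)-7-ethynyl-6-hydroxy-10-methyl-4-methylene-5-oxocyclodeca-1(10),2-dien-8-yl (Z)-2-methylbut-2-enoate | O[C@H]2[C@H](C#C)[C@@H](OC(=O)/C(C)=C\C)C/C(C)=C/C=C\C(=C)C2=O | intermediate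
18 | (6S,7R,8S)-8-angeloyloxy-5-oxogermacra-1(10)E,2Z,4(15),11(13)-tetraen-12,6-olide | C=C1C(=O)O[C@H]2[C@H]1[C@@H](OC(=O)/C(C)=C\C)C/C(C)=C/C=C\C(=C)C2=O | intermediate
19 | (1R,2S,3S,6S,7R,8S,10R)-8-angeloyloxy-1,10:2,3-diepoxy-5-oxogermacra-4(15),11(13)-dien-12,6-olide | C=C1C(=O)O[C@H]2[C@H]1[C@@H](OC(=O)/C(C)=C\C)C[C@@]1(C)O[C@@H]1[C@H]1O[C@H]1C(=C)C2=O | intermediate
20 | (1R,2S,3S,5R,6S,7R,8S,10R)-8-angeloyloxy-1,10:2,3-diepoxy-5-hydroxygermacra-4(15),11(13)-dien-12,6-olide | C=C1C(=O)O[C@H]2[C@H]1[C@@H](OC(=O)/C(C)=C\C)C[C@@]1(C)O[C@@H]1[C@H]1O[C@H]1C(=C)[C@H]2O | target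

## Step count and risks

Total step count: 12 (11 on the main line plus the one-step preparation of 6). Longest linear sequence: 11 steps (1 → 3 → 8 → 9 → 10 → 11 → 13 → 15 → 17 → 18 → 19 → 20).

The three steps most likely to fail are steps 1, 9 and 11.

Step 1 is an unproven catalytic asymmetric dearomatisation; it may give the O-allyl ether, the para-allyl phenol or low ee, and 3 can rearrange or dimerise on standing. The fallback sets out from 1 and comes back at 3. Compound 1 is deprotonated with NaH and its sodium salt is C-allylated with allyl bromide as a suspension in toluene (kinetic contact-ion-pair ortho alkylation), giving racemic 6-allyl-2,6-dimethylcyclohexa-2,4-dien-1-one F1. The enantiomers of F1 are separated by preparative chiral-phase supercritical-fluid chromatography, and the (R)-enantiomer is compound 3.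

Step 9 can stall at a photostationary mixture, and the strained triene 16 can reclose thermally, undergo a 1,7-hydrogen shift, or be mishandled by Pd(OAc)2 in the presence of the terminal alkyne. The fallback sets out from 15 and comes back at 17. The silyl group is removed first (HF·pyridine, THF, 0 °C) to give the tertiary dienol (4aS,5S,6S,7S,8aR)-6-ethynyl-4a,5-dihydroxy-4,8a-dimethyl-4a,5,6,7,8,8a-hexahydronaphthalen-7-yl (Z)-2-methylbut-2-enoate F2. Irradiation of F2 (300 nm, MeCN, −30 °C) opens the ring in the same conrotatory sense, and the trienol ketonises irreversibly to (6S,7S,8S,1(10)E,2Z)-7-ethynyl-6-hydroxy-4,10-dimethyl-5-oxocyclodeca-1(10),2-dien-8-yl (Z)-2-methylbut-2-enoate F3 (C4 epimers), which drains the photoequilibrium. Soft enolisation towards the diene-conjugated C4 (TMSOTf, Et3N, CH2Cl2, −78 °C) gives (6S,7R,8S,1(10)E,2Z)-7-ethynyl-4,10-dimethyl-5,6-bis(trimethylsilyloxy)cyclodeca-1(10),2,4-trien-8-yl (Z)-2-methylbut-2-enoate F4. Pd(OAc)2 in MeCN followed by a citric acid wash then returns 17.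

Step 11 relies on the ring conformation to control two epoxidations at once and may give the wrong diastereomers. The fallback sets out from 18 and comes back at 19, and replaces substrate control by reagent control with chiral dioxiranes (Shi epoxidation), one alkene at a time. The fructose-derived ketone catalyst (KHSO5, K2CO3, MeCN–dimethoxymethane–buffer, 0 °C; catalyst antipode chosen for the 1R,10R sense) epoxidises the E-trisubstituted 1(10)-alkene to (1R,6S,7R,8S,10R)-8-angeloyloxy-1,10-epoxy-5-oxogermacra-2Z,4(15),11(13)-trien-12,6-olide F5. The glucose-derived N-aryl-oxazolidinone ketone catalyst, which is suited to cis-alkenes flanked by a π-system, then epoxidises the 2Z-alkene to return 19.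

## Further compounds

F1 | step 1 | racemic 6-allyl-2,6-dimethylcyclohexa-2,4-dien-1-one | C=CCC1(C)C=CC=C(C)C1=O
F2 | step 9 | (4aS,5S,6S,7S,8aR)-6-ethynyl-4a,5-dihydroxy-4,8a-dimethyl-4a,5,6,7,8,8a-hexahydronaphthalen-7-yl (Z)-2-methylbut-2-enoate | O[C@H]2[C@H](C#C)[C@@H](OC(=O)/C(C)=C\C)C[C@]3(C)C=CC=C(C)[C@@]23O
F3 | step 9 | (6S,7S,8S,1(10)E,2Z)-7-ethynyl-6-hydroxy-4,10-dimethyl-5-oxocyclodeca-1(10),2-dien-8-yl (Z)-2-methylbut-2-enoate (C4 epimers) | O[C@H]2[C@H](C#C)[C@@H](OC(=O)/C(C)=C\C)C/C(C)=C/C=C\C(C)C2=O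
F4 | step 9 | (6S,7R,8S,1(10)E,2Z)-7-ethynyl-4,10-dimethyl-5,6-bis(trimethylsilyloxy)cyclodeca-1(10),2,4-trien-8-yl (Z)-2-methylbut-2-enoate | C[Si](C)(C)O[C@H]2[C@H](C#C)[C@@H](OC(=O)/C(C)=C\C)C/C(C)=C/C=C\C(C)=C2O[Si](C)(C)C
F5 | step 11 | (1R,6S,7R,8S,10R)-8-angeloyloxy-1,10-epoxy-5-oxogermacra-2Z,4(15),11(13)-trien-12,6-olide | C=C1C(=O)O[C@H]2[C@H]1[C@@H](OC(=O)/C(C)=C\C)C[C@@]1(C)O[C@@H]1/C=C\C(=C)C2=O
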